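The C2 and C3 hydroxyls, which sit next to the ester-bearing C1 of the benzene ring, are traced back to a vicinal diol on a cyclohexene. Both C–O bonds are cut together to leave a ring alkene. The key step, a catalytic osmium syn-dihydroxylation, puts both oxygens on in one operation. It exploits the mirror plane through C1 and C4 of the Birch-reduced six-membered ring: C2=C3 and C5=C6 are equivalent, so only the ortho,meta pattern can arise. The precursor is docosyl cyclohexa-2,5-diene-1-carboxylate, with the C22 chain already attached. Double oxidation of the diol then gives a keto tautomer of the catechol, which aromatises.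

Key step: step 3

Remark: the target has no stereocentre and is achiral, so there is no enantiomer to select; the chiral intermediates are racemic, their SMILES give relative configuration only, and all their stereocentres disappear on aromatisation.
Numbering note: in the Why lines, ring atoms are numbered as in the target (C1 ester carbon, C2 and C3 oxygen-bearing, C4 the ring CH2 of the dihydro compounds). Systematic names keep their own numbering.

Step 1
Reactants: 1 benzoic acid
Product: 3 cyclohexa-2,5-diene-1-carboxylic acid, via sodium cyclohexa-2,5-diene-1-carboxylate 2 (not isolated)
Conditions: Na (3.3 equiv), EtOH, liq. NH3, −78 → −33 °C; NH4Cl; aq HCl to pH 3–4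
Reagents that add atoms: none
Why: Birch reduction, in which the carboxylate stabilises negative charge at the ipso and para carbons of the reduced ring, so protons are delivered to C1 and C4 under kinetic control and the skipped 2,5-diene is formed rather than a conjugated isomer.

Step 2
Reactants: 3 cyclohexa-2,5-diene-1-carboxylic acid, 4 1-docosanol
Product: 5 docosyl cyclohexa-2,5-diene-1-carboxylate
Conditions: DCC (1.1 equiv), DMAP (5 mol%), CH2Cl2, 0 °C → rt, Ar
Reagents that add atoms: none
Why: Steglich esterification, in which carbodiimide activation with catalytic DMAP as acyl-transfer agent couples the acid to the unhindered primary alcohol at or below room temperature, and no base strong enough to remove the doubly allylic C1–H is present, so the skipped diene should stay out of conjugation.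

Step 3
Reactants: 5 docosyl cyclohexa-2,5-diene-1-carboxylate
Product: 7 docosyl (1S*,5S*,6R*)-5,6-dihydroxycyclohex-2-ene-1-carboxylate (racemic cis-diol trans to the ester), via cyclic osmate ester 6 (not isolated)
Conditions: OsO4 (1 mol%), NMO (0.95 equiv), THF/t-BuOH/H2O, 0 °C → rt
Reagents that add atoms: osmium tetroxide O=[Os](=O)(=O)=O (catalytic carrier of both oxygens); N-methylmorpholine N-oxide C[N+]1([O-])CCOCC1; water O
Why: OsO4 adds across one cis-disubstituted ring alkene of 5 (C2=C3) in a concerted suprafacial [3+2] cycloaddition to give osmate 6, which water cleaves to diol 7 while NMO takes Os(VI) back to Os(VIII). The closest known reaction type is the catalytic OsO4/NMO mono-dihydroxylation of cyclohexa-1,4-dienes; the product gains no ring, since the five-membered osmate ring made in the cycloaddition is opened again by hydrolysis. C2 and C3 are set cis to each other by the suprafacial delivery of both oxygens, their relation to C1 is set by the CO2R group, which projects over one face of the nearly flat ring and sends osmium to the other, and C1 becomes stereogenic only because the mirror plane is lost, attack on either enantiotopic alkene being equally likely, so 7 is racemic. Regioselectivity needs no control, because the plane through C1 and C4 makes C2=C3 and C5=C6 equivalent and either alkene places the oxygens ortho and meta to the ester carbon. The selectivity that has to be secured is single against double addition: NMO is the limiting reagent, the diene offers two alkenes against one in 7, and the alkene left in 7 has the ester over one face, the axial hydroxyl of the cis-diol over the other and two electron-withdrawing homoallylic C–O bonds. The trans relation of diol and ester also rules out lactonisation, unreacted non-polar 5 should be easy to recover, and any syn adduct would converge on the same target.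

Step 4
Reactants: 7 docosyl (1S*,5S*,6R*)-5,6-dihydroxycyclohex-2-ene-1-carboxylate
Product: 10 Gentiside J (docosyl 2,3-dihydroxybenzoate), via bis(alkoxysulfonium) salt 8 (not isolated), via enedione 9 (not isolated)
Conditions: DMSO (5 equiv), TFAA (2.5 equiv), CH2Cl2, −65 °C; 7 in CH2Cl2/THF; Et3N (8 equiv), −65 → 0 °C, Ar
Reagents that add atoms: none
Why: Swern-type oxidation with TFAA-activated DMSO, a known way from vicinal diols to 1,2-diones and from cyclohexenediols to catechols, in which both carbinols are turned into alkoxysulfonium ions (8) before any base is present, so triethylamine releases the two ketones together and no half-oxidised hydroxy ketone lingers to lose water (the C1–H is moreover cis to the C2–O bond and cannot undergo anti elimination); enedione 9 is an isomer of the catechol, its C2 ketone enolising towards the acidic C1–H and its C3 ketone towards C4–H, so aromatisation needs only proton shifts and removes all three stereocentres, while the chlorine-free activator avoids chlorination of the enol-rich product.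

Compound list
1 | benzoic acid | OC(=O)c1ccccc1 | starting material
2 | sodium cyclohexa-2,5-diene-1-carboxylate (not isolated) | [Na+].[O-]C(=O)C1C=CCC=C1 | intermediate
3 | cyclohexa-2,5-diene-1-carboxylic acid (1,4-dihydrobenzoic acid) | OC(=O)C1C=CCC=C1 | intermediate
4 | 1-docosanol | CCCCCCCCCCCCCCCCCCCCCCO | starting material
5 | docosyl cyclohexa-2,5-diene-1-carboxylate (achiral, mirror plane through C1 and C4) | CCCCCCCCCCCCCCCCCCCCCCOC(=O)C1C=CCC=C1 | intermediate
6 | cyclic osmium(VI) ester of the diol, O–Os(=O)2–O bridge cis-fused across the two carbinol carbons and trans to the ester, racemic (not isolated) | CCCCCCCCCCCCCCCCCCCCCCOC(=O)[C@H]1C=CC[C@H](O2)[C@@H]1O[Os]2(=O)=O | intermediate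
7 | docosyl (1S*,5S*,6R*)-5,6-dihydroxycyclohex-2-ene-1-carboxylate, racemic, cis-diol trans to the ester | CCCCCCCCCCCCCCCCCCCCCCOC(=O)[C@H]1C=CC[C@H](O)[C@@H]1O | intermediate
8 | bis(dimethylsulfonio-oxy) derivative of 7, bis(trifluoroacetate) salt, racemic (not isolated) | CCCCCCCCCCCCCCCCCCCCCCOC(=O)[C@H]1C=CC[C@H](O[S+](C)C)[C@@H]1O[S+](C)C.[O-]C(=O)C(F)(F)F.[O-]C(=O)C(F)(F)F | intermediate
9 | docosyl 5,6-dioxocyclohex-2-ene-1-carboxylate, C1 configurationally labile (not isolated) | CCCCCCCCCCCCCCCCCCCCCCOC(=O)C1C=CCC(=O)C1=O | intermediate
10 | Gentiside J, docosyl 2,3-dihydroxybenzoate (achiral) | CCCCCCCCCCCCCCCCCCCCCCOC(=O)c1cccc(O)c1O | target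

Total step count: 4. Longest linear sequence: 4 steps (1 → 3 → 5 → 7 → 10).

Steps most likely to fail

Step 3 (key step). The second alkene may be osmylated before the first pass is complete. Turnover may also be sluggish because the waxy substrate and the aqueous co-oxidant mix poorly. The fallback runs from 5 back to 7 and secures selectivity by masking one alkene instead of by stoichiometry. One equivalent of Br2 (CH2Cl2, −78 °C) should add to one alkene to give docosyl 5,6-dibromocyclohex-2-ene-1-carboxylate F1. The only alkene left can then be dihydroxylated with catalytic OsO4 and a full charge of NMO to give docosyl 2,3-dibromo-5,6-dihydroxycyclohexane-1-carboxylate F2. Zinc dust (AcOH/Et2O, 0 °C → rt) then removes both bromines reductively and restores the alkene of 7. The face attacked in either addition does not matter, since every diastereomer converges on 10.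

Step 4. One ring oxygen may be lost by β-elimination or dehydration at a half-oxidised stage. Surplus activated DMSO may also methylthiomethylate the electron-rich ring. The fallback runs from 7 back to 10. It is a base-free hypervalent-iodine oxidation that never turns a ring oxygen into a leaving group and is allowed to overshoot, followed by a reduction. IBX (about 2.5 equiv, DMSO/THF, rt) should take the 1,2-diol to the 1,2-dione without C–C cleavage, and the dione aromatises as before. Any material carried on to docosyl 5,6-dioxocyclohexa-1,3-diene-1-carboxylate F3 is returned to 10 by shaking the crude mixture with aqueous Na2S2O4.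

Step 2. The skipped diene may migrate into conjugation through the activated acyl species, whose C1–H is more acidic. Acyl transfer to nitrogen of the carbodiimide adduct may also compete. The fallback runs from 3 and 4 back to 5. It is a Mitsunobu esterification (PPh3, DIAD, THF, 0 °C → rt), which activates the primary alcohol instead of the acid under essentially neutral conditions, so C1–H is never next to an activated acyl group. It makes no new isolable compound.

Further compounds
F1 | step 3 | docosyl 5,6-dibromocyclohex-2-ene-1-carboxylate (racemic, trans-dibromide, C6–Br trans to the ester) | CCCCCCCCCCCCCCCCCCCCCCOC(=O)[C@H]1[C@H](Br)[C@@H](Br)CC=C1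
F2 | step 3 | docosyl 2,3-dibromo-5,6-dihydroxycyclohexane-1-carboxylate (racemic, trans-dibromide, cis-diol drawn trans to the ester) | CCCCCCCCCCCCCCCCCCCCCCOC(=O)[C@H]1[C@H](Br)[C@@H](Br)C[C@H](O)[C@@H]1O
F3 | step 4 | docosyl 5,6-dioxocyclohexa-1,3-diene-1-carboxylate (o-quinone of the target) | CCCCCCCCCCCCCCCCCCCCCCOC(=O)C1=CC=CC(=O)C1=O
F0 | step 2 | none | none
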